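**Retrosynthetic overview**

1. The strategy rests on ring A of the (2S)-flavanone 26: a hexasubstituted benzene (C4a–C8a) whose three mutually meta oxygens (O1 on C8a, OH on C5, OH on C7) are separated by three different carbons (C4a acyl, C6 prenyl, C8 methyl), so each oxygen has to be introduced in a different form.
2. Last disconnections: O7–Si, then C4–C4a (intramolecular Friedel–Crafts acylation of aryloxy acid 23 at the only C–H of ring A), which closes ring C.
3. Key disconnection: ring A itself (bonds C5–C6, C7–C8 and C4a–C5) by thermal benzannulation of 3-alkoxy-2-methylcyclobutenone 12, whose enol-ether oxygen already carries the C2 stereocentre, with prenyl siloxyalkyne 17; the ring ketone becomes C5–OH, the ynol silyl ether C7–OSi and the enol ether O1.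
4. 12 comes from (S)-hydroxy ester 5 (Stille prenylation of a ring B acetophenone, Claisen condensation, asymmetric transfer hydrogenation) and dione 10 (ketene + 1-ethoxypropyne), joined through vinylogous acid chloride 11 so that no bond to C2 is broken; 17 comes from a Kowalski ynolate.
5. Order of ring formation: ring B is bought, ring A is built in step 9, ring C in step 11.

Key step: step 9

Remark: prenyl = 3-methylbut-2-en-1-yl and TIPS = triisopropylsilyl; dione 10 is handled as its enol tautomer, and ketene 8 is taken as a gas stream from a hot-wire ketene generator fed with acetone.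

**Route**

Step 1
Reactants: 1 1-(3-bromo-4-methoxyphenyl)ethan-1-one; 2 tributyl(3-methylbut-2-en-1-yl)stannane
Product: 3 1-[4-methoxy-3-(3-methylbut-2-en-1-yl)phenyl]ethan-1-one
Conditions: Pd(PPh3)4 (5 mol%), DMF, 100 °C, argon
Reagents that add atoms: none
Why: Stille coupling: oxidative addition of the aryl bromide to zerovalent palladium, transmetalation and reductive elimination at the unsubstituted terminus of the η3-prenyl ligand should give the linear prenylarene, the ketone being inert.

Step 2
Reactants: 3 1-[4-methoxy-3-(3-methylbut-2-en-1-yl)phenyl]ethan-1-one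
Product: 4 methyl 3-[4-methoxy-3-(3-methylbut-2-en-1-yl)phenyl]-3-oxopropanoate
Conditions: NaH (2.5 equiv), (MeO)2CO (3 equiv), THF, reflux; then aq. HCl (1 M), 0 °C
Reagents that add atoms: dimethyl carbonate, COC(=O)OC
Why: Claisen condensation of the methyl ketone enolate with dimethyl carbonate, driven to completion by deprotonation of the β-keto ester formed.

Step 3
Reactants: 4 methyl 3-[4-methoxy-3-(3-methylbut-2-en-1-yl)phenyl]-3-oxopropanoate
Product: 5 methyl (3S)-3-hydroxy-3-[4-methoxy-3-(3-methylbut-2-en-1-yl)phenyl]propanoate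
Conditions: RuCl[(S,S)-TsDPEN](p-cymene) (1 mol%), HCO2H–Et3N (5:2), DMF, 40 °C
Reagents that add atoms: none
Why: Noyori asymmetric transfer hydrogenation: by the usual aryl-ketone model (CH–π contact between the aryl group and the η6-cymene) the (S,S)-catalyst should deliver hydride to the Re face of the ketone and set the (S)-carbinol, leaving ester and trisubstituted alkene untouched.

Step 4
Reactants: 6 acetone; 7 1-ethoxyprop-1-yne
Product: 9 3-ethoxy-2-methylcyclobut-2-en-1-one, via ketene 8 (not isolated)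
Conditions: acetone vapour through a hot-wire ketene generator (about 700 °C); gas stream into 7, CH2Cl2, 0 °C
Reagents that add atoms: none
Why: Cracking of acetone gives ketene and methane, and the [2+2] cycloaddition of ketene with the ynol ether is polarity-controlled (the methyl-bearing alkyne carbon attacks the ketene carbonyl carbon), which places methyl at C2 and ethoxy at C3 of the cyclobutenone.

Step 5
Reactants: 9 3-ethoxy-2-methylcyclobut-2-en-1-one
Product: 10 3-hydroxy-2-methylcyclobut-2-en-1-one (enol of 2-methylcyclobutane-1,3-dione)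
Conditions: aq. HCl (2 M), THF, 0 °C → rt
Reagents that add atoms: water, O
Why: Acid hydrolysis of the vinylogous ester (protonation at C2, addition of water at C3, loss of ethanol) should give the strongly acidic dione, isolated as its crystalline enol.

Step 6
Reactants: 10 3-hydroxy-2-methylcyclobut-2-en-1-one; 5 methyl (3S)-3-hydroxy-3-[4-methoxy-3-(3-methylbut-2-en-1-yl)phenyl]propanoate
Product: 12 methyl (3S)-3-[4-methoxy-3-(3-methylbut-2-en-1-yl)phenyl]-3-[(2-methyl-3-oxocyclobut-1-en-1-yl)oxy]propanoate, via 3-chloro-2-methylcyclobut-2-en-1-one 11 (not isolated)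
Conditions: 10 (1.3 equiv), (COCl)2, DMF (cat.), CH2Cl2, 0 °C → rt, then evaporation; then 5, 2,6-lutidine, DMAP (cat.), CH2Cl2, −20 → 0 °C
Reagents that add atoms: none
Why: Vinylogous acyl substitution: 10 is a vinylogous carboxylic acid and 11 its acid chloride, so DMAP-assisted addition–elimination of the alcohol at C3 should form the enol ether under non-acidic conditions, and because only the O–H bond of 5 is broken the (S) centre is carried over with retention.

Step 7
Reactants: 13 4-methylpent-3-enoic acid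
Product: 14 ethyl 4-methylpent-3-enoate
Conditions: EtI, K2CO3, DMF, rt
Reagents that add atoms: iodoethane, CCI
Why: O-alkylation of the carboxylate under mild base avoids the acid-catalysed lactonisation to which this β,γ-unsaturated acid is prone.

Step 8
Reactants: 14 ethyl 4-methylpent-3-enoate
Product: 17 triisopropyl[(5-methylhex-4-en-1-yn-1-yl)oxy]silane, via lithium dibromoenolate 15 (not isolated), via lithium ynolate 16 (not isolated)
Conditions: CH2Br2, lithium 2,2,6,6-tetramethylpiperidide (LiTMP, 2.2 equiv), THF, −78 °C; n-BuLi, −78 → 0 °C; i-Pr3SiCl, −78 → 0 °C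
Reagents that add atoms: dibromomethane, BrCBr; chlorotriisopropylsilane, CC(C)[Si](Cl)(C(C)C)C(C)C
Why: Kowalski ester homologation stopped at the ynolate: LiCHBr2 adds to the ester, the dibromoketone is enolised to 15, bromine–lithium exchange triggers the 1,2-shift of the prenyl-bearing carbon to give 16, and the bulky silyl chloride traps the ynolate on oxygen.

Step 9
Reactants: 12 methyl (3S)-3-[4-methoxy-3-(3-methylbut-2-en-1-yl)phenyl]-3-[(2-methyl-3-oxocyclobut-1-en-1-yl)oxy]propanoate; 17 triisopropyl[(5-methylhex-4-en-1-yn-1-yl)oxy]silane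
Product: 22 methyl (3S)-3-[5-hydroxy-2-methyl-4-prenyl-3-(triisopropylsilyloxy)phenoxy]-3-(4-methoxy-3-prenylphenyl)propanoate, via vinylketene 18 (not isolated), via vinylcyclobutenone 19 (not isolated), via dienylketene 20 (not isolated), via cyclohexadienone 21 (not isolated)
Conditions: 17 (1.5 equiv), 2,6-di-tert-butyl-4-methylpyridine (10 mol%), toluene (0.3 M), 80 → 110 °C, sealed tube, argon
Reagents that add atoms: none
Why: Proposed new method: heating should open 12 by 4π electrocyclic cleavage of the C5–C4a bond to vinylketene 18, whose ketene carbon (future C5) is attacked by the prenyl-bearing carbon of 17 in a polarity-controlled [2+2] that gives 19 and forms C5–C6 and C7–C8; 19 opens reversibly to dienylketene 20, which closes and tautomerises through 21 to the phenol. The closest known reaction type is the Danheiser benzannulation of 3-alkyl- and 3-arylcyclobutenones with siloxyalkynes to resorcinol monosilyl ethers; new here is a 3-alkoxycyclobutenone (a vinylogous ester) as the vinylketene source, although thermal opening of 3-alkoxycyclobutenones to vinylketenes and of 3-alkoxy-4-vinylcyclobutenones to phenols are each known separately. Ring A is closed by a thermal 6π electrocyclisation of 20 (bond C4a–C5) followed by enolisation, the four-membered ring of 19 being only transient. No stereocentre is created (the quaternary carbon of 19 is destroyed again), and C2 is a spectator because none of its bonds is made or broken. The step needs regioselectivity in the ketene–ynol ether [2+2], which the polarity of the siloxyalkyne secures (prenyl ends between the C5 and C7 oxygens, methyl next to O1), and it needs the benzylic C2–O bond of the vinylogous ester to survive, for which a non-polar solvent, an acid scavenger and the lowest effective temperature are chosen.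

Step 10
Reactants: 22 methyl (3S)-3-[5-hydroxy-2-methyl-4-prenyl-3-(triisopropylsilyloxy)phenoxy]-3-(4-methoxy-3-prenylphenyl)propanoate
Product: 23 (3S)-3-[5-hydroxy-2-methyl-4-prenyl-3-(triisopropylsilyloxy)phenoxy]-3-(4-methoxy-3-prenylphenyl)propanoic acid
Conditions: LiOH·H2O (3 equiv), THF–H2O (3:1), 0 °C → rt; then aq. HCl (1 M) to pH 3, 0 °C
Reagents that add atoms: lithium hydroxide, [Li+].[OH-]
Why: Saponification of the methyl ester should outrun E1cB loss of the poor aryloxide leaving group, the aryl silyl ether is shielded by its two ortho substituents, and C2 is not touched.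

Step 11
Reactants: 23 (3S)-3-[5-hydroxy-2-methyl-4-prenyl-3-(triisopropylsilyloxy)phenoxy]-3-(4-methoxy-3-prenylphenyl)propanoic acid
Product: 25 (2S)-5-hydroxy-2-(4-methoxy-3-prenylphenyl)-8-methyl-6-prenyl-7-(triisopropylsilyloxy)chroman-4-one, via mixed trifluoroacetic anhydride 24 (not isolated)
Conditions: (CF3CO)2O (1.2 equiv), CH2Cl2 (0.02 M), −20 → 0 °C; then aq. NaHCO3
Reagents that add atoms: none
Why: Intramolecular Friedel–Crafts acylation through the mixed anhydride: C4a is the only free position of ring A and is ortho, ortho and para to three oxygens, so the six-membered pyranone should close at low temperature without a Lewis acid, and the new ketone then ties up the C5 hydroxyl in a hydrogen bond.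

Step 12
Reactants: 25 (2S)-5-hydroxy-2-(4-methoxy-3-prenylphenyl)-8-methyl-6-prenyl-7-(triisopropylsilyloxy)chroman-4-one
Product: 26 (2S)-5,7-dihydroxy-2-[4-methoxy-3-(3-methylbut-2-en-1-yl)phenyl]-8-methyl-6-(3-methylbut-2-en-1-yl)chroman-4-one
Conditions: Bu4NF (1.2 equiv), AcOH (1.2 equiv), THF, 0 °C
Reagents that add atoms: none
Why: Fluoride cleavage of the aryl silyl ether, which is activated as a vinylogous silyl ester para to the C4 ketone; the acetic acid buffer keeps phenoxide and enolate concentrations low, so retro-oxa-Michael opening of ring C and loss of the C2 configuration should not occur.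

**Compound list**

1 | 1-(3-bromo-4-methoxyphenyl)ethan-1-one | CC(=O)c1ccc(OC)c(Br)c1 | starting material
2 | tributyl(3-methylbut-2-en-1-yl)stannane | CCCC[Sn](CCCC)(CCCC)CC=C(C)C | starting material
3 | 1-[4-methoxy-3-(3-methylbut-2-en-1-yl)phenyl]ethan-1-one | CC(=O)c1ccc(OC)c(CC=C(C)C)c1 | intermediate
4 | methyl 3-[4-methoxy-3-(3-methylbut-2-en-1-yl)phenyl]-3-oxopropanoate | COC(=O)CC(=O)c1ccc(OC)c(CC=C(C)C)c1 | intermediate
5 | methyl (3S)-3-hydroxy-3-[4-methoxy-3-(3-methylbut-2-en-1-yl)phenyl]propanoate | COC(=O)C[C@H](O)c1ccc(OC)c(CC=C(C)C)c1 | intermediate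
6 | acetone | CC(C)=O | starting material
7 | 1-ethoxyprop-1-yne | CCOC#CC | starting material
8 | ketene (ethenone) | C=C=O | intermediate
9 | 3-ethoxy-2-methylcyclobut-2-en-1-one | CCOC1=C(C)C(=O)C1 | intermediate
10 | 3-hydroxy-2-methylcyclobut-2-en-1-one (enol of 2-methylcyclobutane-1,3-dione) | CC1=C(O)CC1=O | intermediate
11 | 3-chloro-2-methylcyclobut-2-en-1-one | CC1=C(Cl)CC1=O | intermediate
12 | methyl (3S)-3-[4-methoxy-3-(3-methylbut-2-en-1-yl)phenyl]-3-[(2-methyl-3-oxocyclobut-1-en-1-yl)oxy]propanoate | COC(=O)C[C@H](OC1=C(C)C(=O)C1)c1ccc(OC)c(CC=C(C)C)c1 | intermediate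
13 | 4-methylpent-3-enoic acid | CC(C)=CCC(=O)O | starting material
14 | ethyl 4-methylpent-3-enoate | CCOC(=O)CC=C(C)C | intermediate
15 | lithium 1,1-dibromo-5-methylhexa-1,4-dien-2-olate (lithium dibromoenolate) | [Li]OC(CC=C(C)C)=C(Br)Br | intermediate
16 | lithium 5-methylhex-4-en-1-yn-1-olate (lithium ynolate) | [Li]OC#CCC=C(C)C | intermediate
17 | triisopropyl[(5-methylhex-4-en-1-yn-1-yl)oxy]silane | CC(C)=CCC#CO[Si](C(C)C)(C(C)C)C(C)C | intermediate
18 | methyl (3S)-3-(4-methoxy-3-prenylphenyl)-3-[(3-methyl-4-oxobuta-1,3-dien-2-yl)oxy]propanoate (vinylketene) | COC(=O)C[C@H](OC(=C)C(C)=C=O)c1ccc(OC)c(CC=C(C)C)c1 | intermediate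
19 | methyl (3S)-3-(4-methoxy-3-prenylphenyl)-3-({1-[1-methyl-4-oxo-3-prenyl-2-(triisopropylsilyloxy)cyclobut-2-en-1-yl]ethenyl}oxy)propanoate (vinylcyclobutenone, both epimers at the ring quaternary carbon) | COC(=O)C[C@H](OC(=C)C1(C)C(=O)C(CC=C(C)C)=C1O[Si](C(C)C)(C(C)C)C(C)C)c1ccc(OC)c(CC=C(C)C)c1 | intermediate
20 | methyl (3S)-3-(4-methoxy-3-prenylphenyl)-3-{[3-methyl-6-oxo-5-prenyl-4-(triisopropylsilyloxy)hexa-1,3,5-trien-2-yl]oxy}propanoate (dienylketene) | COC(=O)C[C@H](OC(=C)C(C)=C(O[Si](C(C)C)(C(C)C)C(C)C)C(CC=C(C)C)=C=O)c1ccc(OC)c(CC=C(C)C)c1 | intermediate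
21 | methyl (3S)-3-(4-methoxy-3-prenylphenyl)-3-{[2-methyl-5-oxo-4-prenyl-3-(triisopropylsilyloxy)cyclohexa-1,3-dien-1-yl]oxy}propanoate (cyclohexadienone) | COC(=O)C[C@H](OC1=C(C)C(O[Si](C(C)C)(C(C)C)C(C)C)=C(CC=C(C)C)C(=O)C1)c1ccc(OC)c(CC=C(C)C)c1 | intermediate
22 | methyl (3S)-3-[5-hydroxy-2-methyl-4-prenyl-3-(triisopropylsilyloxy)phenoxy]-3-(4-methoxy-3-prenylphenyl)propanoate | COC(=O)C[C@H](Oc1cc(O)c(CC=C(C)C)c(O[Si](C(C)C)(C(C)C)C(C)C)c1C)c1ccc(OC)c(CC=C(C)C)c1 | intermediate
23 | (3S)-3-[5-hydroxy-2-methyl-4-prenyl-3-(triisopropylsilyloxy)phenoxy]-3-(4-methoxy-3-prenylphenyl)propanoic acid | OC(=O)C[C@H](Oc1cc(O)c(CC=C(C)C)c(O[Si](C(C)C)(C(C)C)C(C)C)c1C)c1ccc(OC)c(CC=C(C)C)c1 | intermediate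
24 | mixed anhydride of 23 with trifluoroacetic acid | O=C(OC(=O)C(F)(F)F)C[C@H](Oc1cc(O)c(CC=C(C)C)c(O[Si](C(C)C)(C(C)C)C(C)C)c1C)c1ccc(OC)c(CC=C(C)C)c1 | intermediate
25 | (2S)-5-hydroxy-2-(4-methoxy-3-prenylphenyl)-8-methyl-6-prenyl-7-(triisopropylsilyloxy)chroman-4-one | COc1ccc([C@@H]2CC(=O)c3c(O)c(CC=C(C)C)c(O[Si](C(C)C)(C(C)C)C(C)C)c(C)c3O2)cc1CC=C(C)C | intermediate
26 | (2S)-5,7-dihydroxy-2-[4-methoxy-3-(3-methylbut-2-en-1-yl)phenyl]-8-methyl-6-(3-methylbut-2-en-1-yl)chroman-4-one | COc1ccc([C@@H]2CC(=O)c3c(O)c(CC=C(C)C)c(O)c(C)c3O2)cc1CC=C(C)C | target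

**Step count and risks**

Total step count: 12. Longest linear sequence: 8 steps (1, 2, 3, 6, 9, 10, 11, 12).

Steps most likely to fail:

1. Step 9 (carries the label). The alkoxy-substituted cyclobutenone may open too slowly, so that ionisation or elimination at the benzylic C2–O bond (loss of the ether, erosion of configuration) overtakes the cascade; the vinylketene may also be captured by the phenol that is being formed instead of by the alkyne. Fallback by known reactions only, in which ring A is assembled first by directed metalation and the C2–O1 bond is then made by Mitsunobu inversion; it sets out from keto ester 4 (with commercial 5-bromobenzene-1,3-diol) and comes back to the route at target 26. The diol is protected with MeOCH2Cl and i-Pr2NEt as 1-bromo-3,5-bis(methoxymethoxy)benzene F1. Lithiation between the two acetal oxygens (lithium diisopropylamide, THF, −78 °C), CuBr·SMe2 and prenyl bromide give 5-bromo-1,3-bis(methoxymethoxy)-2-prenylbenzene F2. The two remaining ring positions are equivalent, so a second deprotonation next to bromine (lithium 2,2,6,6-tetramethylpiperidide, −78 °C) and MeI give only 1-bromo-3,5-bis(methoxymethoxy)-2-methyl-4-prenylbenzene F3. Bromine–lithium exchange (n-BuLi, −78 °C), B(OMe)3 and H2O2/NaOH give 3,5-bis(methoxymethoxy)-2-methyl-4-prenylphenol F4. Transfer hydrogenation of 4 with the enantiomeric catalyst RuCl[(R,R)-TsDPEN](p-cymene) gives methyl (3R)-3-hydroxy-3-(4-methoxy-3-prenylphenyl)propanoate F5. Mitsunobu coupling of F4 with F5 (PPh3, DIAD, toluene, 0 °C) should give, with inversion, methyl (3S)-3-[3,5-bis(methoxymethoxy)-2-methyl-4-prenylphenoxy]-3-(4-methoxy-3-prenylphenyl)propanoate F6. Saponification as in step 10 gives (3S)-3-[3,5-bis(methoxymethoxy)-2-methyl-4-prenylphenoxy]-3-(4-methoxy-3-prenylphenyl)propanoic acid F7, and ring closure as in step 11 gives (2S)-2-(4-methoxy-3-prenylphenyl)-5,7-bis(methoxymethoxy)-8-methyl-6-prenylchroman-4-one F8. HCl in MeOH at 40 °C then removes both acetals to give 26.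

2. Step 6. Substitution at the vinylogous acid chloride may be slow for this hindered secondary benzylic alcohol, so that dehydration of the β-hydroxy ester to the cinnamate, attack at the ring carbonyl with ring opening, or ionisation of the product ether on work-up competes. Fallback that forms the O–C(benzylic) bond instead of the O–C(sp2) bond; it sets out from keto ester 4 and dione 10 and comes back at 12. Compound 4 is reduced with RuCl[(R,R)-TsDPEN](p-cymene) to methyl (3R)-3-hydroxy-3-(4-methoxy-3-prenylphenyl)propanoate F9. F9 is then coupled with 10 under Mitsunobu conditions (PPh3, DIAD, THF, −20 → 0 °C); the symmetric oxyanion of the acidic dione should attack the activated carbinol carbon with inversion and give 12 directly.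

3. Step 11. The trifluoroacetic acid set free may protonate the prenyl double bonds (ring closure onto the free C5 hydroxyl, or addition of the acid), or the phenol may be acylated in place of C4a. Fallback by an anionic ring closure (Parham cyclisation) that needs no acid; it sets out from ester 22 and comes back at target 26. Silylation of the C5 hydroxyl (i-Pr3SiOTf, 2,6-lutidine, CH2Cl2, 0 °C) gives methyl (3S)-3-[2-methyl-4-prenyl-3,5-bis(triisopropylsilyloxy)phenoxy]-3-(4-methoxy-3-prenylphenyl)propanoate F10. N-Bromosuccinimide (CH2Cl2, −78 °C) should brominate the one free, most electron-rich position of ring A to give methyl (3S)-3-[2-bromo-6-methyl-4-prenyl-3,5-bis(triisopropylsilyloxy)phenoxy]-3-(4-methoxy-3-prenylphenyl)propanoate F11. Bromine–lithium exchange (t-BuLi, 2.1 equiv, THF, −100 °C) and attack of the aryllithium on the methyl ester close ring C to (2S)-2-(4-methoxy-3-prenylphenyl)-8-methyl-6-prenyl-5,7-bis(triisopropylsilyloxy)chroman-4-one F12. The buffered fluoride conditions of step 12 (2.4 equiv) then give 26.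

**Further compounds**

F1 | step 9 | 1-bromo-3,5-bis(methoxymethoxy)benzene | COCOc1cc(Br)cc(OCOC)c1
F2 | step 9 | 5-bromo-1,3-bis(methoxymethoxy)-2-(3-methylbut-2-en-1-yl)benzene | COCOc1cc(Br)cc(OCOC)c1CC=C(C)C
F3 | step 9 | 1-bromo-3,5-bis(methoxymethoxy)-2-methyl-4-(3-methylbut-2-en-1-yl)benzene | COCOc1cc(Br)c(C)c(OCOC)c1CC=C(C)C
F4 | step 9 | 3,5-bis(methoxymethoxy)-2-methyl-4-(3-methylbut-2-en-1-yl)phenol | COCOc1cc(O)c(C)c(OCOC)c1CC=C(C)C
F5 | step 9 | methyl (3R)-3-hydroxy-3-[4-methoxy-3-(3-methylbut-2-en-1-yl)phenyl]propanoate | COC(=O)C[C@@H](O)c1ccc(OC)c(CC=C(C)C)c1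
F6 | step 9 | methyl (3S)-3-[3,5-bis(methoxymethoxy)-2-methyl-4-prenylphenoxy]-3-(4-methoxy-3-prenylphenyl)propanoate | COC(=O)C[C@H](Oc1cc(OCOC)c(CC=C(C)C)c(OCOC)c1C)c1ccc(OC)c(CC=C(C)C)c1
F7 | step 9 | (3S)-3-[3,5-bis(methoxymethoxy)-2-methyl-4-prenylphenoxy]-3-(4-methoxy-3-prenylphenyl)propanoic acid | OC(=O)C[C@H](Oc1cc(OCOC)c(CC=C(C)C)c(OCOC)c1C)c1ccc(OC)c(CC=C(C)C)c1
F8 | step 9 | (2S)-2-(4-methoxy-3-prenylphenyl)-5,7-bis(methoxymethoxy)-8-methyl-6-prenylchroman-4-one | COc1ccc([C@@H]2CC(=O)c3c(OCOC)c(CC=C(C)C)c(OCOC)c(C)c3O2)cc1CC=C(C)C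
F9 | step 6 | methyl (3R)-3-hydroxy-3-[4-methoxy-3-(3-methylbut-2-en-1-yl)phenyl]propanoate | COC(=O)C[C@@H](O)c1ccc(OC)c(CC=C(C)C)c1
F10 | step 11 | methyl (3S)-3-[2-methyl-4-prenyl-3,5-bis(triisopropylsilyloxy)phenoxy]-3-(4-methoxy-3-prenylphenyl)propanoate | COC(=O)C[C@H](Oc1cc(O[Si](C(C)C)(C(C)C)C(C)C)c(CC=C(C)C)c(O[Si](C(C)C)(C(C)C)C(C)C)c1C)c1ccc(OC)c(CC=C(C)C)c1
F11 | step 11 | methyl (3S)-3-[2-bromo-6-methyl-4-prenyl-3,5-bis(triisopropylsilyloxy)phenoxy]-3-(4-methoxy-3-prenylphenyl)propanoate | COC(=O)C[C@H](Oc1c(Br)c(O[Si](C(C)C)(C(C)C)C(C)C)c(CC=C(C)C)c(O[Si](C(C)C)(C(C)C)C(C)C)c1C)c1ccc(OC)c(CC=C(C)C)c1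
F12 | step 11 | (2S)-2-(4-methoxy-3-prenylphenyl)-8-methyl-6-prenyl-5,7-bis(triisopropylsilyloxy)chroman-4-one | COc1ccc([C@@H]2CC(=O)c3c(O[Si](C(C)C)(C(C)C)C(C)C)c(CC=C(C)C)c(O[Si](C(C)C)(C(C)C)C(C)C)c(C)c3O2)cc1CC=C(C)C
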